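The route rests on disconnecting the oxirane at its CH2 carbon: C3 of the three-membered ring is bonded only to the ring oxygen and to the quaternary C2, so it can be added as a one-carbon unit to an aryl ketone whose carbonyl oxygen becomes the ring oxygen. In one operation a catalytic asymmetric sulfoxonium-ylide methylene transfer forms the C2–C3 bond and the C3–O bond, closes the oxirane and sets the only stereocentre. Its precursor is the aryl ketone ArC(=O)CH2OC(=O)iPr, which already carries the side-chain isobutyrate and has the phenol masked as a triisopropylsilyl ether; the phenol ester is put on last.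

Key step: step 4

Assumption: the sense of induction of the lanthanum–lithium binaphthoxide catalyst cannot be taken over from methyl ketones, because the CH2O arm is larger than methyl and can coordinate. The (S)-BINOL complex is written in step 4; the (R)-BINOL complex is to be used instead if a first run shows addition to the Re face.

Remark: the phenol is carried as a TIPS ether. An aryl silyl ether ortho to a ketone meets a carboxylate in step 3 and a neighbouring alkoxide in step 4, and the bulkier silicon resists both cleavage and O-to-O migration while still leaving with fluoride.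

Step 1
Reactants: 1 1,4-dimethoxy-2-methylbenzene (2,5-dimethoxytoluene); 2 chloroacetyl chloride
Product: 4 2-chloro-1-(2-hydroxy-5-methoxy-4-methylphenyl)ethan-1-one, via dimethoxy chloroketone 3 (not isolated)
Conditions: AlCl3 (2.5 equiv), CH2Cl2, 0 °C then reflux; ice/aq. HCl
Reagents that add atoms: chloroacetyl chloride, ClCC(Cl)=O
Why: Friedel–Crafts acylation takes place at the ring carbon para to the methyl group and ortho to a methoxy group, and the aluminium chelate between the new carbonyl oxygen and that neighbouring methoxy oxygen then loses chloromethane, so that only the ether ortho to the ketone is cleaved (chelation-controlled ortho-demethylation) while the remote methoxy group stays.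

Step 2
Reactants: 4 2-chloro-1-(2-hydroxy-5-methoxy-4-methylphenyl)ethan-1-one; 5 triisopropylsilyl trifluoromethanesulfonate
Product: 6 2-chloro-1-[5-methoxy-4-methyl-2-(triisopropylsilyloxy)phenyl]ethan-1-one
Conditions: TIPSOTf (1.2 equiv), 2,6-lutidine (1.5 equiv), CH2Cl2, −78 → 0 °C
Reagents that add atoms: triisopropylsilyl trifluoromethanesulfonate, CC(C)[Si](OS(=O)(=O)C(F)(F)F)(C(C)C)C(C)C
Why: O-Silylation of a phenol by a silyl triflate is fast even at −78 °C, and the hindered, weakly basic 2,6-lutidine can neither alkylate on the chloroketone nor build up the phenoxide that would otherwise close to a benzofuran-3(2H)-one by displacing chloride.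

Step 3
Reactants: 6 2-chloro-1-[5-methoxy-4-methyl-2-(triisopropylsilyloxy)phenyl]ethan-1-one; 7 isobutyric acid
Product: 8 2-[5-methoxy-4-methyl-2-(triisopropylsilyloxy)phenyl]-2-oxoethyl 2-methylpropanoate
Conditions: iPrCO2H (1.5 equiv), iPr2NEt (1.3 equiv), NaI (10 mol %), MeCN, rt → 40 °C
Reagents that add atoms: isobutyric acid (2-methylpropanoic acid), CC(C)C(=O)O
Why: SN2 displacement at a phenacyl carbon by a carboxylate, helped by in situ Finkelstein exchange to the iodide, is the standard phenacyl ester synthesis, and the amine-buffered, water-free medium does not attack the hindered aryl silyl ether.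

Step 4
Reactants: 8 2-[5-methoxy-4-methyl-2-(triisopropylsilyloxy)phenyl]-2-oxoethyl 2-methylpropanoate; 9 trimethylsulfoxonium iodide
Product: 12 [(2S)-2-[5-methoxy-4-methyl-2-(triisopropylsilyloxy)phenyl]oxiran-2-yl]methyl 2-methylpropanoate, via dimethylsulfoxonium methylide 10 (not isolated), via sulfoxonium betaine 11 (not isolated)
Conditions: 10 (1.2 equiv; from 9, NaH, THF, reflux), (S)-La–Li3–tris(binaphthoxide) (5 mol %), tris(2,4,6-trimethoxyphenyl)phosphine oxide (5 mol %), MS 5 Å, THF, rt
Reagents that add atoms: trimethylsulfoxonium iodide, C[S+](C)(C)=O.[I-] (the CH2 is delivered through its ylide, [CH2-][S+](C)(C)=O)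
Why: Proposed new method: the closest known reaction is the lanthanum–lithium binaphthoxide/phosphine oxide-catalysed Corey–Chaykovsky epoxidation of aryl and alkyl methyl ketones with this same ylide, extended here to an α-acyloxy ketone, a substrate class on which it has not been tried. Lanthanum activates the ketone oxygen while a lithium binaphthoxide site positions the ylide, whose carbon adds to the carbonyl carbon (new C–CH2 bond) to give betaine 11; its alkoxide then displaces dimethyl sulfoxide from the adjacent CH2 in a 3-exo-tet closure (new CH2–O bond), which forms the oxirane, the only ring made. The single stereocentre, the quaternary oxirane carbon, is set under catalyst control in the addition, which has to occur on the Si face of the carbonyl (priority O > CH2OCOiPr > aryl) to give the (S)-oxirane; the ring closure does not touch that carbon. The selectivity needed is therefore facial, and what the substrate offers the catalyst is the size difference between the twisted ortho-silyloxyaryl group and the CH2O arm, which take the places of aryl and methyl in the established ketones. Chemoselectivity for the ketone rests on the low reactivity of a branched alkyl ester toward a stabilised sulfoxonium ylide at room temperature, the bulky TIPS group should not migrate onto the betaine alkoxide, and enolisation of the ketone is reversible and should only slow the reaction.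

Step 5
Reactants: 12 [(2S)-2-[5-methoxy-4-methyl-2-(triisopropylsilyloxy)phenyl]oxiran-2-yl]methyl 2-methylpropanoate; 13 isobutyric anhydride
Product: 14 4-methoxy-5-methyl-2-[(2S)-2-{[(2-methylpropanoyl)oxy]methyl}oxiran-2-yl]phenyl 2-methylpropanoate
Conditions: (iPrCO)2O (4 equiv), anhydrous CsF (2.5 equiv), DMAP (10 mol %), DMF, 0 °C → rt
Reagents that add atoms: isobutyric anhydride, CC(C)C(=O)OC(=O)C(C)C
Why: Fluoride cleaves the aryl O–Si bond and the phenoxide is acylated at once by the excess anhydride (desilylative acylation, DMAP-assisted acyl transfer), so that it is not left free to open the neighbouring oxirane, while the alkyl ester, the oxirane and its quaternary stereocentre, none of which is attacked by fluoride at this temperature, stay as they are.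

Compound list
1 | 1,4-dimethoxy-2-methylbenzene (2,5-dimethoxytoluene) | COc1ccc(OC)c(C)c1 | starting material
2 | chloroacetyl chloride | ClCC(Cl)=O | starting material
3 | 2-chloro-1-(2,5-dimethoxy-4-methylphenyl)ethan-1-one | COc1cc(C(=O)CCl)c(OC)cc1C | intermediate (not isolated)
4 | 2-chloro-1-(2-hydroxy-5-methoxy-4-methylphenyl)ethan-1-one | COc1cc(C(=O)CCl)c(O)cc1C | intermediate
5 | triisopropylsilyl trifluoromethanesulfonate | CC(C)[Si](OS(=O)(=O)C(F)(F)F)(C(C)C)C(C)C | starting material
6 | 2-chloro-1-[5-methoxy-4-methyl-2-(triisopropylsilyloxy)phenyl]ethan-1-one | COc1cc(C(=O)CCl)c(O[Si](C(C)C)(C(C)C)C(C)C)cc1C | intermediate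
7 | isobutyric acid (2-methylpropanoic acid) | CC(C)C(=O)O | starting material
8 | 2-[5-methoxy-4-methyl-2-(triisopropylsilyloxy)phenyl]-2-oxoethyl 2-methylpropanoate | COc1cc(C(=O)COC(=O)C(C)C)c(O[Si](C(C)C)(C(C)C)C(C)C)cc1C | intermediate
9 | trimethylsulfoxonium iodide | C[S+](C)(C)=O.[I-] | starting material
10 | dimethylsulfoxonium methylide | [CH2-][S+](C)(C)=O | intermediate (not isolated)
11 | sulfoxonium betaine, (R)-configured alkoxide ArC(O−)(CH2OC(=O)iPr)CH2S(+)(=O)Me2 with Ar = 5-methoxy-4-methyl-2-(triisopropylsilyloxy)phenyl; same spatial arrangement at carbon as in 12 | COc1cc([C@@]([O-])(COC(=O)C(C)C)C[S+](C)(C)=O)c(O[Si](C(C)C)(C(C)C)C(C)C)cc1C | intermediate (not isolated)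
12 | [(2S)-2-[5-methoxy-4-methyl-2-(triisopropylsilyloxy)phenyl]oxiran-2-yl]methyl 2-methylpropanoate | COc1cc([C@@]2(COC(=O)C(C)C)CO2)c(O[Si](C(C)C)(C(C)C)C(C)C)cc1C | intermediate
13 | isobutyric anhydride (2-methylpropanoic anhydride) | CC(C)C(=O)OC(=O)C(C)C | starting material
14 | 4-methoxy-5-methyl-2-[(2S)-2-{[(2-methylpropanoyl)oxy]methyl}oxiran-2-yl]phenyl 2-methylpropanoate | COc1cc([C@@]2(COC(=O)C(C)C)CO2)c(OC(=O)C(C)C)cc1C | target

Total step count: 5. Longest linear sequence: 5 steps (1 → 4 → 6 → 8 → 12 → 14).

Steps most likely to fail

Step 4 (Proposed new method). Facial selectivity may be poor because the CH2O arm is not as small as methyl, or because two-point binding of the α-acyloxy ketone changes the face the catalyst exposes. The reaction may also stall through enolisation, and the isobutyryl group may shift within the betaine. The fallback uses known chemistry and replaces carbon transfer to a ketone by oxygen transfer to an alkene. It sets out from ketone 8. Wittig methylenation (Ph3P=CH2, THF, −78 → 0 °C) should give 2-[5-methoxy-4-methyl-2-(triisopropylsilyloxy)phenyl]prop-2-en-1-yl 2-methylpropanoate F1. DIBAL-H (CH2Cl2, −78 °C) should free the allylic alcohol 2-[5-methoxy-4-methyl-2-(triisopropylsilyloxy)phenyl]prop-2-en-1-ol F2. Sharpless asymmetric epoxidation (Ti(OiPr)4, D-(−)-diethyl tartrate, t-BuOOH, MS 4 Å, CH2Cl2, −20 °C) should then give the glycidol [(2R)-2-[5-methoxy-4-methyl-2-(triisopropylsilyloxy)phenyl]oxiran-2-yl]methanol F3. D-tartrate is chosen because the face rule of this reaction has L-tartrate turn 2-substituted allyl alcohols into the (S)-glycidols. The (R)-alcohol is the one whose isobutyrate is (S): the descriptor changes on acylation, the geometry does not. A Payne rearrangement of F3 would be degenerate and would return the same enantiomer. Acylation with isobutyric anhydride 13, Et3N and DMAP in CH2Cl2 at 0 °C comes back to the route at 12.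

Step 5. The phenoxide set free beside the oxirane may open it by 5-exo attack on the ring CH2, giving a 3-hydroxy-2,3-dihydrobenzofuran, faster than it is acylated; or the fluoride may be held back by the anhydride so that desilylation stalls. The fallback puts both esters in place before the oxirane exists and forms the ring last. It sets out from ketone 8. The same CsF/isobutyric anhydride exchange, applied where nothing can be opened, should give 2-{5-methoxy-4-methyl-2-[(2-methylpropanoyl)oxy]phenyl}-2-oxoethyl 2-methylpropanoate F4. Takai–Lombardo methylenation (Zn, CH2Br2, TiCl4, THF), which is not basic and spares esters, should give 2-{5-methoxy-4-methyl-2-[(2-methylpropanoyl)oxy]phenyl}prop-2-en-1-yl 2-methylpropanoate F5. Shi epoxidation with a sugar-derived oxazolidinone ketone of the kind used for 1,1-disubstituted alkenes (Oxone, buffered MeCN/water, 0 °C), in the enantiomeric series that delivers the (S)-oxirane, comes back to the route at the target 14.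

Step 1. Ether cleavage may stop short of completion or go on to the second methoxy group, and some acylation may occur next to the other methoxy group. The fallback builds the same hydroxy ketone by acyl migration from oxygen to carbon. It sets out from chloroacetyl chloride 2, which with purchased 4-methoxy-3-methylphenol F6 (pyridine, CH2Cl2, 0 °C) should give 4-methoxy-3-methylphenyl chloroacetate F7. Fries rearrangement (AlCl3, chlorobenzene, about 100 °C, or TiCl4) should move the acyl group to the ortho position para to the methyl group, the other ortho position being flanked by the methyl, and comes back to the route at 4.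

Further compounds
F1 | step 4 | 2-[5-methoxy-4-methyl-2-(triisopropylsilyloxy)phenyl]prop-2-en-1-yl 2-methylpropanoate | COc1cc(C(=C)COC(=O)C(C)C)c(O[Si](C(C)C)(C(C)C)C(C)C)cc1C
F2 | step 4 | 2-[5-methoxy-4-methyl-2-(triisopropylsilyloxy)phenyl]prop-2-en-1-ol | COc1cc(C(=C)CO)c(O[Si](C(C)C)(C(C)C)C(C)C)cc1C
F3 | step 4 | [(2R)-2-[5-methoxy-4-methyl-2-(triisopropylsilyloxy)phenyl]oxiran-2-yl]methanol | COc1cc([C@@]2(CO)CO2)c(O[Si](C(C)C)(C(C)C)C(C)C)cc1C
F4 | step 5 | 2-{5-methoxy-4-methyl-2-[(2-methylpropanoyl)oxy]phenyl}-2-oxoethyl 2-methylpropanoate | COc1cc(C(=O)COC(=O)C(C)C)c(OC(=O)C(C)C)cc1C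
F5 | step 5 | 2-{5-methoxy-4-methyl-2-[(2-methylpropanoyl)oxy]phenyl}prop-2-en-1-yl 2-methylpropanoate | COc1cc(C(=C)COC(=O)C(C)C)c(OC(=O)C(C)C)cc1C
F6 | step 1 | 4-methoxy-3-methylphenol (purchased for the fallback, not made) | COc1ccc(O)cc1C
F7 | step 1 | 4-methoxy-3-methylphenyl chloroacetate | COc1ccc(OC(=O)CCl)cc1C
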